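**Strategy.** Number the cyclohexene C1 (C–Me), C2 (=CH), C3 (CH–stilbenylaryl), C4 (CH–aroyl), C5 (CH–aryl), C6 (CH2). The ring is cut (3+3) at C6–C1 and C3–C4. The feature exploited: the aroyl C=O, C4, C5 and C6 are a γ-keto alkyl chain, i.e. a ring-opened 1,3-diarylcyclobutanol, and C1–C3 are an allene benzylic to the electron-rich resorcinol ring. In one flask, palladium-catalysed enantioselective strain-release cleavage of the achiral cyclobutanol joins C6 to C1 of a propargylic carbonate and sets C5; the resulting enol silane then closes C4–C3 onto the gold-activated aryl allene. Benzyl ethers mask all eight phenols.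

Key step: step 8

Assumption: 3-bromo-1,1-dimethoxycyclobutane is taken as purchasable, and the enantiomer of the ferrocenyl P,N ligand that leads to the (R)-configured benzylic centre is to be identified in a test reaction.

**Step 1**
Reactants: 1 4-bromobenzene-1,3-diol
Product: 2 2,4-bis(benzyloxy)-1-bromobenzene
Conditions: BnBr, K2CO3, DMF, 60 °C
Reagents that add atoms: benzyl bromide BrCc1ccccc1
Why: Williamson ether synthesis, in which both phenoxides are alkylated by benzyl bromide under carbonate base.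

**Step 2**
Reactants: 2 2,4-bis(benzyloxy)-1-bromobenzene; 3 3-bromo-1,1-dimethoxycyclobutane
Product: 5 3-[2,4-bis(benzyloxy)phenyl]cyclobutan-1-one, via dimethyl ketal 4 (not isolated)
Conditions: NiI2 (10 mol %), 4,4'-di-tert-butyl-2,2'-bipyridine, NaI, pyridine, Zn, DMPU, 60 °C; then 1 M HCl, THF, rt
Reagents that add atoms: water O
Why: Nickel-catalysed reductive cross-electrophile coupling should join the aryl bromide (oxidative addition to zerovalent nickel) with the cyclobutyl radical from the secondary bromide, and the acidic work-up hydrolyses the ketal to the achiral ketone.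

**Step 3**
Reactants: 2 2,4-bis(benzyloxy)-1-bromobenzene; 5 3-[2,4-bis(benzyloxy)phenyl]cyclobutan-1-one
Product: 7 cis-1,3-bis[2,4-bis(benzyloxy)phenyl]cyclobutan-1-ol (hydroxyl cis to the 3-aryl group), via aryllithium 6 (not isolated)
Conditions: n-BuLi, THF, −78 °C; then 5, −78 to 0 °C; aq. NH4Cl
Reagents that add atoms: none
Why: Bromine–lithium exchange and 1,2-addition of the aryllithium to the cyclobutanone anti to the 3-aryl group should give mainly the cis alcohol, an achiral compound whose two C1–CH2 ring bonds are enantiotopic.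

**Step 4**
Reactants: 8 5-bromo-2,4-dihydroxybenzaldehyde
Product: 9 2,4-bis(benzyloxy)-5-bromobenzaldehyde
Conditions: BnBr, K2CO3, DMF, 60 °C
Reagents that add atoms: benzyl bromide BrCc1ccccc1
Why: Williamson ether synthesis, with excess reagent and heating to alkylate the hydrogen-bonded 2-hydroxyl as well.

**Step 5**
Reactants: 10 3,5-bis(benzyloxy)benzaldehyde
Product: 11 1,3-bis(benzyloxy)-5-ethenylbenzene
Conditions: Ph3PCH3Br, KOtBu, THF, 0 °C to rt
Reagents that add atoms: methyltriphenylphosphonium bromide C[P+](c1ccccc1)(c1ccccc1)c1ccccc1.[Br-]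
Why: Wittig methylenation of the aldehyde with the non-stabilised ylide.

**Step 6**
Reactants: 9 2,4-bis(benzyloxy)-5-bromobenzaldehyde; 11 1,3-bis(benzyloxy)-5-ethenylbenzene
Product: 12 2,4-bis(benzyloxy)-5-[(E)-2-[3,5-bis(benzyloxy)phenyl]ethenyl]benzaldehyde
Conditions: Pd(OAc)2, P(o-tol)3, Et3N, DMF, 100 °C
Reagents that add atoms: none
Why: Mizoroki–Heck coupling, in which syn-carbopalladation and syn-β-hydride elimination should deliver the (E)-stilbene while aldehyde and benzyl ethers are inert.

**Step 7**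
Reactants: 12 2,4-bis(benzyloxy)-5-[(E)-2-[3,5-bis(benzyloxy)phenyl]ethenyl]benzaldehyde
Product: 14 1-{2,4-bis(benzyloxy)-5-[(E)-2-[3,5-bis(benzyloxy)phenyl]ethenyl]phenyl}but-2-yn-1-yl methyl carbonate (racemic), via magnesium alkoxide 13 (not isolated)
Conditions: CH3C≡CMgBr, THF, 0 °C; then ClCO2Me, 0 °C to rt
Reagents that add atoms: 1-propynylmagnesium bromide CC#C[Mg]Br; methyl chloroformate COC(=O)Cl
Why: Grignard 1,2-addition to the aldehyde and acylation of the alkoxide in the same flask; the carbonate is racemic, which does not matter because its stereocentre becomes the trigonal allene terminus.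

**Step 8**
Reactants: 7 cis-1,3-bis[2,4-bis(benzyloxy)phenyl]cyclobutan-1-ol; 14 the propargylic methyl carbonate
Product: 17 [2,4-bis(benzyloxy)phenyl][(1S,2S,6R)-6-[2,4-bis(benzyloxy)phenyl]-2-{2,4-bis(benzyloxy)-5-[(E)-2-[3,5-bis(benzyloxy)phenyl]ethenyl]phenyl}-4-methylcyclohex-3-en-1-yl]methanone, via aryl allene 15 (not isolated), via enol silane 16 (not isolated)
Conditions: Pd2(dba)3·CHCl3 (2.5 mol %), N,N-dimethyl-1-[2-(diphenylphosphino)ferrocenyl]ethylamine (PPFA, 6 mol %, the usual unlike diastereomer, as the enantiomer that delivers the 3R ketone 15), toluene, 50 °C; then i-Pr2NEt (2.2 equiv), Me3SiOTf (3 equiv), CH2Cl2, 0 °C; then Ph3PAuNTf2 (10 mol %), 0 °C to rt; aq. NaHCO3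
Reagents that add atoms: none
Why: Proposed new method: zerovalent palladium ionises carbonate 14 with loss of CO2 to an allenylpalladium methoxide that exchanges with cyclobutanol 7, and ligand-controlled, strain-driven β-carbon elimination of one of the two enantiotopic C1–CH2 ring bonds followed by C(sp3)–C(sp2) reductive elimination gives allene 15, which forms the CH2–C(Me) bond and sets the benzylic centre (closest known type: palladium-catalysed asymmetric ring-opening arylation, alkenylation and allenylation of tert-cyclobutanols). In the same flask the new aryl ketone is silylated to the Z enol silane 16, and cationic monovalent gold turns the electron-rich aryl allene into a flat gold-bound allyl cation whose benzylic terminus is captured by the enol silane, forming the CH(aroyl)–CH(aryl) bond, after which protodeauration by the ammonium triflate leaves the C(Me)=CH double bond (closest known type: gold-catalysed carbocyclisation of silyl enol ethers onto alkynes and allenes). The cyclohexene ring closes in a 6-(enolexo)-endo-trig mode. The centre bearing the 2,4-bis(benzyloxy)phenyl group is set by the chiral P,N ligand, and it controls the two new centres through a chair-like transition state in which that aryl group, the enol silane carbon and the E-configured cation terminus are all equatorial, the α-keto centre being also the epimerisable, thermodynamically preferred one. The step needs allenyl rather than propargyl coupling and reductive elimination rather than β-hydride elimination (bidentate ligand, hindered benzylic propargyl terminus), attack at the benzylic allyl terminus rather than the methyl-bearing one (only the former gives a six-membered ring), and capture by the tethered nucleophile rather than Friedel–Crafts attack by the benzyloxyarenes, which is why the ketone is converted into the enol silane before the allene is activated.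

**Step 9**
Reactants: 17 the octabenzyl ether of the target
Product: 18 (2,4-dihydroxyphenyl)[(1S,2S,6R)-6-(2,4-dihydroxyphenyl)-2-{2,4-dihydroxy-5-[(E)-2-(3,5-dihydroxyphenyl)ethenyl]phenyl}-4-methylcyclohex-3-en-1-yl]methanone (CNP0327388.1)
Conditions: BCl3, pentamethylbenzene, CH2Cl2, −78 °C; MeOH quench
Reagents that add atoms: none
Why: Lewis-acid debenzylation in which BCl3 activates each aryl benzyl ether and pentamethylbenzene traps the benzyl cation irreversibly (Friedel–Crafts), which at −78 °C should spare both alkenes and the ketone and touches no stereocentre.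

**Compound list**

1 | 4-bromobenzene-1,3-diol | Oc1ccc(Br)c(O)c1 | starting material
2 | 2,4-bis(benzyloxy)-1-bromobenzene | Brc1ccc(OCc2ccccc2)cc1OCc1ccccc1 | intermediate
3 | 3-bromo-1,1-dimethoxycyclobutane | COC1(OC)CC(Br)C1 | starting material
4 | 2,4-bis(benzyloxy)-1-(3,3-dimethoxycyclobutyl)benzene | COC1(OC)CC(c2ccc(OCc3ccccc3)cc2OCc2ccccc2)C1 | intermediate
5 | 3-[2,4-bis(benzyloxy)phenyl]cyclobutan-1-one | O=C1CC(c2ccc(OCc3ccccc3)cc2OCc2ccccc2)C1 | intermediate
6 | [2,4-bis(benzyloxy)phenyl]lithium | [Li]c1ccc(OCc2ccccc2)cc1OCc1ccccc1 | intermediate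
7 | cis-1,3-bis[2,4-bis(benzyloxy)phenyl]cyclobutan-1-ol (OH cis to the 3-aryl group, achiral) | O[C@@]1(c2ccc(OCc3ccccc3)cc2OCc2ccccc2)C[C@@H](c2ccc(OCc3ccccc3)cc2OCc2ccccc2)C1 | intermediate
8 | 5-bromo-2,4-dihydroxybenzaldehyde | O=Cc1cc(Br)c(O)cc1O | starting material
9 | 2,4-bis(benzyloxy)-5-bromobenzaldehyde | O=Cc1cc(Br)c(OCc2ccccc2)cc1OCc1ccccc1 | intermediate
10 | 3,5-bis(benzyloxy)benzaldehyde | O=Cc1cc(OCc2ccccc2)cc(OCc2ccccc2)c1 | starting material
11 | 1,3-bis(benzyloxy)-5-ethenylbenzene | C=Cc1cc(OCc2ccccc2)cc(OCc2ccccc2)c1 | intermediate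
12 | 2,4-bis(benzyloxy)-5-[(E)-2-[3,5-bis(benzyloxy)phenyl]ethenyl]benzaldehyde | O=Cc1cc(/C=C/c2cc(OCc3ccccc3)cc(OCc3ccccc3)c2)c(OCc2ccccc2)cc1OCc1ccccc1 | intermediate
13 | bromomagnesium 1-{2,4-bis(benzyloxy)-5-[(E)-2-[3,5-bis(benzyloxy)phenyl]ethenyl]phenyl}but-2-yn-1-olate (racemic) | CC#CC(O[Mg]Br)c1cc(/C=C/c2cc(OCc3ccccc3)cc(OCc3ccccc3)c2)c(OCc2ccccc2)cc1OCc1ccccc1 | intermediate
14 | 1-{2,4-bis(benzyloxy)-5-[(E)-2-[3,5-bis(benzyloxy)phenyl]ethenyl]phenyl}but-2-yn-1-yl methyl carbonate (racemic) | CC#CC(OC(=O)OC)c1cc(/C=C/c2cc(OCc3ccccc3)cc(OCc3ccccc3)c2)c(OCc2ccccc2)cc1OCc1ccccc1 | intermediate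
15 | (3R)-1,3-bis[2,4-bis(benzyloxy)phenyl]-7-{2,4-bis(benzyloxy)-5-[(E)-2-[3,5-bis(benzyloxy)phenyl]ethenyl]phenyl}-5-methylhepta-5,6-dien-1-one (both allene-axis epimers) | O=C(c1ccc(OCc2ccccc2)cc1OCc1ccccc1)C[C@H](c1ccc(OCc2ccccc2)cc1OCc1ccccc1)CC(C)=C=Cc1cc(/C=C/c2cc(OCc3ccccc3)cc(OCc3ccccc3)c2)c(OCc2ccccc2)cc1OCc1ccccc1 | intermediate
16 | (Z)-trimethylsilyl enol ether of 15 | C[Si](C)(C)O/C(c1ccc(OCc2ccccc2)cc1OCc1ccccc1)=C\[C@H](c1ccc(OCc2ccccc2)cc1OCc1ccccc1)CC(C)=C=Cc1cc(/C=C/c2cc(OCc3ccccc3)cc(OCc3ccccc3)c2)c(OCc2ccccc2)cc1OCc1ccccc1 | intermediate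
17 | [2,4-bis(benzyloxy)phenyl][(1S,2S,6R)-6-[2,4-bis(benzyloxy)phenyl]-2-{2,4-bis(benzyloxy)-5-[(E)-2-[3,5-bis(benzyloxy)phenyl]ethenyl]phenyl}-4-methylcyclohex-3-en-1-yl]methanone | CC1=C[C@H](c2cc(/C=C/c3cc(OCc4ccccc4)cc(OCc4ccccc4)c3)c(OCc3ccccc3)cc2OCc2ccccc2)[C@@H](C(=O)c2ccc(OCc3ccccc3)cc2OCc2ccccc2)[C@H](c2ccc(OCc3ccccc3)cc2OCc2ccccc2)C1 | intermediate
18 | (2,4-dihydroxyphenyl)[(1S,2S,6R)-6-(2,4-dihydroxyphenyl)-2-{2,4-dihydroxy-5-[(E)-2-(3,5-dihydroxyphenyl)ethenyl]phenyl}-4-methylcyclohex-3-en-1-yl]methanone | CC1=C[C@H](c2cc(/C=C/c3cc(O)cc(O)c3)c(O)cc2O)[C@@H](C(=O)c2ccc(O)cc2O)[C@H](c2ccc(O)cc2O)C1 | target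

**Totals.** Total step count: 9. Longest linear sequence: 5 steps (1, 2, 3, 8, 9, or equally 4, 6, 7, 8, 9).

**Steps most likely to fail**

1. Step 8 (bears the label). What may go wrong:
   - β-hydride elimination or poor discrimination of the enantiotopic ring bonds at the alkylpalladium stage;
   - cross-talk of palladium residues, amine and gold in one flask;
   - transfer of the uncontrolled allene axis to the new benzylic centre if the gold-bound allene is captured before it flattens.

   The fallback uses known reactions only, sets out from 12 and 7 and comes back at 17. Alkoxide 13, made from 12 as in step 7, is treated in the same flask with NaAlH2(OCH2CH2OMe)2 and then I2 (hydroxyl-directed trans-hydroalumination, iodinolysis) to give the (Z)-iodo allylic alcohol F1. F1 is O-methylated (NaH, MeI) to the methyl ether F2. F2 and 7 are joined by the palladium-catalysed enantioselective ring-opening alkenylation of the cyclobutanol (Pd(OAc)2, the unlike diastereomer of PPFA as the enantiomer that gives the 3R centre, Cs2CO3, toluene) to give the isolated keto ether F3. LiN(SiMe3)2 and Me3SiCl at −78 °C convert F3 into the enol silane F4. Catalytic Me3SiOTf at −78 °C then ionises the benzylic allylic methyl ether to a free, planar allyl cation that the enol silane captures (Mukaiyama-type SN1 alkylation through the same chair-like closure), giving 17.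

2. Step 9. What may go wrong: incomplete cleavage of eight ethers, transfer of benzyl cations to the resorcinol rings, and loss of the oxidation-prone free octaphenol during quench and chromatography. The fallback sets out from 17 and comes back at 18. The BCl3/pentamethylbenzene cleavage is quenched and the crude polyphenol is acetylated at once (Ac2O, pyridine) to the stable, chromatographable octaacetate F5, from which partly benzylated material can be separated and recycled. Mild methanolysis (K2CO3, MeOH, 0 °C) then releases 18.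

3. Step 2. What may go wrong: slow oxidative addition of the electron-rich, ortho-substituted aryl bromide to zerovalent nickel, so that reduction and homocoupling of the cyclobutyl bromide take over. The fallback sets out from 2 and comes back at 5. Suzuki–Miyaura alkenylation of 2 (CH2=CHBF3K, PdCl2(dppf), Cs2CO3, THF/H2O) gives the styrene F6. [2+2] Cycloaddition with dichloroketene generated from Cl3CCOCl and Zn(Cu) in Et2O gives the dichlorocyclobutanone F7 with the aryl group at C3. Zn in AcOH removes both chlorines to give 5.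

**Further compounds**

F1 | step 8 | (2Z)-1-{2,4-bis(benzyloxy)-5-[(E)-2-[3,5-bis(benzyloxy)phenyl]ethenyl]phenyl}-3-iodobut-2-en-1-ol (racemic) | C/C(I)=C/C(O)c1cc(/C=C/c2cc(OCc3ccccc3)cc(OCc3ccccc3)c2)c(OCc2ccccc2)cc1OCc1ccccc1
F2 | step 8 | methyl ether of F1 (racemic) | C/C(I)=C/C(OC)c1cc(/C=C/c2cc(OCc3ccccc3)cc(OCc3ccccc3)c2)c(OCc2ccccc2)cc1OCc1ccccc1
F3 | step 8 | (3R,5Z)-1,3-bis[2,4-bis(benzyloxy)phenyl]-7-{2,4-bis(benzyloxy)-5-[(E)-2-[3,5-bis(benzyloxy)phenyl]ethenyl]phenyl}-7-methoxy-5-methylhept-5-en-1-one (both C7 epimers) | O=C(c1ccc(OCc2ccccc2)cc1OCc1ccccc1)C[C@H](c1ccc(OCc2ccccc2)cc1OCc1ccccc1)C/C(C)=C\C(OC)c1cc(/C=C/c2cc(OCc3ccccc3)cc(OCc3ccccc3)c2)c(OCc2ccccc2)cc1OCc1ccccc1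
F4 | step 8 | (Z)-trimethylsilyl enol ether of F3 | C[Si](C)(C)O/C(c1ccc(OCc2ccccc2)cc1OCc1ccccc1)=C\[C@H](c1ccc(OCc2ccccc2)cc1OCc1ccccc1)C/C(C)=C\C(OC)c1cc(/C=C/c2cc(OCc3ccccc3)cc(OCc3ccccc3)c2)c(OCc2ccccc2)cc1OCc1ccccc1
F5 | step 9 | octaacetate of 18 | CC1=C[C@H](c2cc(/C=C/c3cc(OC(C)=O)cc(OC(C)=O)c3)c(OC(C)=O)cc2OC(C)=O)[C@@H](C(=O)c2ccc(OC(C)=O)cc2OC(C)=O)[C@H](c2ccc(OC(C)=O)cc2OC(C)=O)C1
F6 | step 2 | 2,4-bis(benzyloxy)-1-ethenylbenzene | C=Cc1ccc(OCc2ccccc2)cc1OCc1ccccc1
F7 | step 2 | 3-[2,4-bis(benzyloxy)phenyl]-2,2-dichlorocyclobutan-1-one (racemic) | O=C1CC(c2ccc(OCc3ccccc3)cc2OCc2ccccc2)C1(Cl)Cl
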